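**Retrosynthetic overview**
1. The target is the diformate of (13S)-labd-7-ene-3β,15-diol. The C11–C12 bond is cut to give a C15 drimane diene (exocyclic C9=C11, made from a C9 ketone) and a C5 chiral-pool bromide that carries C13.
2. Key disconnection: the C3–C4 bond of ring A (C1–C5, C10). A tertiary C4 radical, made by hydrogen-atom transfer to an isopropenyl group, closes ring A onto a C3 aldehyde. One operation gives the quaternary gem-dimethyl C4, the C3 carbinol centre and the trans-decalin.
3. The precursor maps onto (R)-carvone: the carvone ring is ring B (C5–C10) with C17 and the C7=C8 alkene already in place. Its carbonyl is C9, its stereocentre is C5, and its isopropenyl group becomes C4/C18/C19.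
4. C10 (with C20 and the C1–C3 chain) is set by two α′-alkylations anti to the isopropenyl group. Ring order: ring B is bought, ring A is closed in step 4, the side chain is joined in step 8, and the formates come last.

Key step: step 4

Numbering remark: atom labels C1–C20 refer to labdane numbering of the target.
Assumption: the C3 hydroxyl is carried unprotected from step 5 to step 9 (excess ylide in step 5 and excess 9-BBN in step 8 allow for its acidic proton), and (R)-2-methylbutane-1,4-diol is taken as a purchasable chiral-pool diol.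

Step 1
Reactants: 1 (R)-(−)-carvone
Product: 3 (5R,6S)-2,6-dimethyl-5-(prop-1-en-2-yl)cyclohex-2-en-1-one, via lithium dienolate 2 (not isolated)
Conditions: LDA, THF, −78 °C; MeI, −78 → 0 °C
Reagents that add atoms: iodomethane, CI
Why: Kinetic deprotonation at the α′-CH2 gives the cross-conjugated lithium dienolate, which is C-methylated (enolate alkylation); the new centre should form mainly trans to the isopropenyl group but is planarised again in step 2, so both epimers converge.

Step 2
Reactants: 3 (5R,6S)-2,6-dimethyl-5-(prop-1-en-2-yl)cyclohex-2-en-1-one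
Product: 5 (5S,6S)-2,6-dimethyl-6-(prop-2-en-1-yl)-5-(prop-1-en-2-yl)cyclohex-2-en-1-one, via lithium enolate 4 (not isolated)
Conditions: LDA, THF, −78 °C; allyl bromide, DMPU, −78 → 0 °C
Reagents that add atoms: allyl bromide, C=CCBr
Why: Allylation of the tetrasubstituted enolate (enolate alkylation forming a quaternary centre) should occur on the face anti to the pseudo-axial isopropenyl group, which places allyl trans and methyl cis to it, as C10 of the trans-decalin requires.

Step 3
Reactants: 5 (5S,6S)-2,6-dimethyl-6-(prop-2-en-1-yl)-5-(prop-1-en-2-yl)cyclohex-2-en-1-one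
Product: 6 3-[(1S,6S)-1,3-dimethyl-2-oxo-6-(prop-1-en-2-yl)cyclohex-3-en-1-yl]propanal
Conditions: PdCl2(PhCN)2 (cat.), CuCl2·2H2O (cat.), AgNO2 (cat.), O2 (1 atm), t-BuOH/MeNO2 15:1, rt
Reagents that add atoms: dioxygen, O=O
Why: A nitrite-modified, aldehyde-selective Wacker oxidation should oxidise the monosubstituted alkene next to the quaternary carbon at its terminal carbon, while the 1,1-disubstituted isopropenyl group and the enone are inert to Wacker conditions and no stereocentre is touched.

Step 4
Reactants: 6 3-[(1S,6S)-1,3-dimethyl-2-oxo-6-(prop-1-en-2-yl)cyclohex-3-en-1-yl]propanal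
Product: 9 (4aS,6S,8aS)-6-hydroxy-2,5,5,8a-tetramethyl-4a,5,6,7,8,8a-hexahydronaphthalen-1(4H)-one, via tertiary C4 radical 7 (not isolated), via C3 alkoxyl radical 8 (not isolated)
Conditions: Fe(acac)3 (30 mol %), PhSiH3, EtOH (dilute, degassed), 60 °C
Reagents that add atoms: none
Why: An iron hydride formed from Fe(acac)3 and PhSiH3 in EtOH transfers a hydrogen atom to the CH2 terminus of the electron-rich isopropenyl group (Markovnikov MHAT) to give the tertiary C4 radical 7, which adds 6-exo-trig to the aldehyde carbon C3 through a chair transition state; the alkoxyl radical 8 is then reduced by iron(II) and protonated by EtOH, which returns iron(III). The closest known reaction type is the iron-hydride HAT-triggered reductive cyclisation of alkene-tethered ketones, together with the intermolecular HAT coupling of unactivated alkenes with aldehydes. Ring A is closed by 6-exo-trig radical attack on the C=O group, which forms the C3–C4 bond and turns the isopropenyl carbon into the quaternary gem-dimethyl C4. The trans ring fusion follows from the fixed C5 and C10 centres, because the radical and the aldehyde chain are trans-diequatorial on ring B with the C10 methyl axial; the C3 centre is controlled by the chair transition state, in which the carbonyl oxygen is pseudo-equatorial and free of 1,3-diaxial contacts with H-1α and H-5α, which should give the 3β (3S) alcohol. The step needs HAT to the isopropenyl group in preference to the trisubstituted enone and ring closure faster than reduction of 7: the electron-poor enone is a poor HAT acceptor and cannot trap 7 intramolecularly (only a four-membered ring would result), and high dilution favours the unimolecular closure.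

Step 5
Reactants: 9 (4aS,6S,8aS)-6-hydroxy-2,5,5,8a-tetramethyl-4a,5,6,7,8,8a-hexahydronaphthalen-1(4H)-one
Product: 10 (2S,4aS,8aR)-1,1,4a,6-tetramethyl-5-methylidene-1,2,3,4,4a,5,8,8a-octahydronaphthalen-2-ol
Conditions: Ph3PCH3Br (excess), KOt-Bu, toluene, 0 → 90 °C
Reagents that add atoms: methyltriphenylphosphonium bromide, C[P+](c1ccccc1)(c1ccccc1)c1ccccc1.[Br-]
Why: Wittig methylenation under salt-free, high-temperature conditions suited to hindered ketones converts the C9 carbonyl into the exocyclic C9=C11 alkene; the excess ylide only deprotonates the 3-OH, and C5 and C10 (no α-hydrogen) cannot epimerise.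

Step 6
Reactants: 11 (R)-2-methylbutane-1,4-diol
Product: 12 (R)-4-[(tert-butyldiphenylsilyl)oxy]-2-methylbutan-1-ol
Conditions: TBDPSCl (1.0 equiv), imidazole, CH2Cl2, −40 → 0 °C
Reagents that add atoms: tert-butyl(chloro)diphenylsilane, CC(C)(C)[Si](Cl)(c1ccccc1)c1ccccc1
Why: Silylation with the bulky chlorosilane should occur preferentially at the primary hydroxyl remote from the methyl branch (steric differentiation of two primary alcohols), with the minor regioisomer removed by chromatography and the stereocentre untouched.

Step 7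
Reactants: 12 (R)-4-[(tert-butyldiphenylsilyl)oxy]-2-methylbutan-1-ol
Product: 13 (R)-(4-bromo-3-methylbutoxy)(tert-butyl)diphenylsilane
Conditions: CBr4, PPh3, CH2Cl2, 0 °C
Reagents that add atoms: carbon tetrabromide, BrC(Br)(Br)Br
Why: The Appel reaction converts the primary alcohol into the bromide under neutral conditions that touch neither the silyl ether nor the adjacent stereocentre.

Step 8
Reactants: 10 (2S,4aS,8aR)-1,1,4a,6-tetramethyl-5-methylidene-1,2,3,4,4a,5,8,8a-octahydronaphthalen-2-ol; 13 (R)-(4-bromo-3-methylbutoxy)(tert-butyl)diphenylsilane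
Product: 15 (3S,5R,9S,10R,13S)-15-[(tert-butyldiphenylsilyl)oxy]labd-7-en-3-ol, via B-alkyl-9-BBN borane 14 (not isolated)
Conditions: 9-BBN dimer (excess), THF, rt → 50 °C; then 13, NiCl2·glyme (cat.), trans-N,N′-dimethylcyclohexane-1,2-diamine (cat.), KOt-Bu, i-BuOH, dioxane, rt; aq. NaOH work-up
Reagents that add atoms: none
Why: 9-BBN should add only to the exocyclic C9=C11 bond of the diene (anti-Markovnikov, boron on C11) from the α-face opposite the axial C10 methyl, so that H-9 is α and the C11 arm β; the alkylborane is then joined to the primary bromide by a nickel/diamine-catalysed alkyl–alkyl Suzuki coupling that tolerates β-hydrogens and leaves C13 untouched.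

Step 9
Reactants: 15 (3S,5R,9S,10R,13S)-15-[(tert-butyldiphenylsilyl)oxy]labd-7-en-3-ol
Product: 16 (3S,5R,9S,10R,13S)-labd-7-ene-3,15-diol
Conditions: TBAF, THF, rt
Reagents that add atoms: none
Why: Fluoride cleavage of the primary silyl ether (desilylation) frees the C15 hydroxyl; nothing else in the molecule is fluoride-labile.

Step 10
Reactants: 16 (3S,5R,9S,10R,13S)-labd-7-ene-3,15-diol
Product: 17 (3S,5R,9S,10R,13S)-labd-7-ene-3,15-diyl diformate
Conditions: HCO2H/Ac2O (premixed at 55 °C, cooled), pyridine, CH2Cl2, 0 °C → rt
Reagents that add atoms: acetic formic anhydride, CC(=O)OC=O, made from formic acid, OC=O, and acetic anhydride, CC(=O)OC(C)=O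
Why: The mixed anhydride transfers the small formyl group selectively (O-formylation) to both the primary and the hindered equatorial secondary hydroxyl under basic, non-isomerising conditions, so the C7=C8 alkene stays in place.

**Compound list**
1 | (R)-(−)-carvone | CC1=CC[C@H](CC1=O)C(C)=C | starting material
2 | lithium dienolate of 1 (C1–OLi, C1=C6) | [Li]OC1=C[C@H](C(C)=C)CC=C1C | intermediate
3 | (5R,6S)-2,6-dimethyl-5-(prop-1-en-2-yl)cyclohex-2-en-1-one (trans-6-methylcarvone) | CC1=CC[C@@H](C(C)=C)[C@H](C)C1=O | intermediate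
4 | lithium enolate of 3 (C1–OLi, C1=C6) | [Li]OC1=C(C)[C@H](C(C)=C)CC=C1C | intermediate
5 | (5S,6S)-2,6-dimethyl-6-(prop-2-en-1-yl)-5-(prop-1-en-2-yl)cyclohex-2-en-1-one | CC1=CC[C@@H](C(C)=C)[C@](C)(CC=C)C1=O | intermediate
6 | 3-[(1S,6S)-1,3-dimethyl-2-oxo-6-(prop-1-en-2-yl)cyclohex-3-en-1-yl]propanal | CC1=CC[C@@H](C(C)=C)[C@](C)(CCC=O)C1=O | intermediate
7 | tertiary C4 radical from 6 (2-propyl radical at the former isopropenyl carbon) | CC1=CC[C@@H]([C](C)C)[C@](C)(CCC=O)C1=O | intermediate
8 | C3 alkoxyl radical of 9 | CC1=CC[C@H]2C(C)(C)[C@@H]([O])CC[C@]2(C)C1=O | intermediate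
9 | (4aS,6S,8aS)-6-hydroxy-2,5,5,8a-tetramethyl-4a,5,6,7,8,8a-hexahydronaphthalen-1(4H)-one (3β-hydroxy-11-nordrim-7-en-9-one) | CC1=CC[C@H]2C(C)(C)[C@@H](O)CC[C@]2(C)C1=O | intermediate
10 | (2S,4aS,8aR)-1,1,4a,6-tetramethyl-5-methylidene-1,2,3,4,4a,5,8,8a-octahydronaphthalen-2-ol (drima-7,9(11)-dien-3β-ol) | CC1=CC[C@H]2C(C)(C)[C@@H](O)CC[C@]2(C)C1=C | intermediate
11 | (R)-2-methylbutane-1,4-diol | OC[C@H](C)CCO | starting material
12 | (R)-4-[(tert-butyldiphenylsilyl)oxy]-2-methylbutan-1-ol | OC[C@H](C)CCO[Si](c1ccccc1)(c1ccccc1)C(C)(C)C | intermediate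
13 | (R)-(4-bromo-3-methylbutoxy)(tert-butyl)diphenylsilane | BrC[C@H](C)CCO[Si](c1ccccc1)(c1ccccc1)C(C)(C)C | intermediate
14 | B-alkyl-9-BBN borane: 11-(9-borabicyclo[3.3.1]nonan-9-yl)drim-7-en-3β-ol as its O-(9-BBN) borinate | CC1=CC[C@H]2C(C)(C)[C@@H](OB3C4CCCC3CCC4)CC[C@]2(C)[C@H]1CB1C2CCCC1CCC2 | intermediate
15 | (3S,5R,9S,10R,13S)-15-[(tert-butyldiphenylsilyl)oxy]labd-7-en-3-ol | CC1=CC[C@H]2C(C)(C)[C@@H](O)CC[C@]2(C)[C@H]1CC[C@H](C)CCO[Si](c1ccccc1)(c1ccccc1)C(C)(C)C | intermediate
16 | (3S,5R,9S,10R,13S)-labd-7-ene-3,15-diol | CC1=CC[C@H]2C(C)(C)[C@@H](O)CC[C@]2(C)[C@H]1CC[C@H](C)CCO | intermediate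
17 | (3S,5R,9S,10R,13S)-labd-7-ene-3,15-diyl diformate (CNP0137609.1) | CC1=CC[C@H]2C(C)(C)[C@@H](OC=O)CC[C@]2(C)[C@H]1CC[C@H](C)CCOC=O | target

**Step count**
Total steps: 10. Longest linear sequence: 8 (steps 1–5 and 8–10; steps 6–7 prepare the side-chain bromide).

**Steps most likely to fail, with fallbacks**

Step 4 (key step). The 6-exo addition of the tertiary radical to the aldehyde is reversible through β-scission of the alkoxyl radical, so reduction of the radical to the isopropyl compound may outrun productive trapping. The fallback sets out from 6 and comes back at 9. Markovnikov addition of HBr (HBr/AcOH, CH2Cl2, 0 °C) to the isopropenyl group should give the tertiary bromide 3-[(1S,6R)-6-(2-bromopropan-2-yl)-1,3-dimethyl-2-oxocyclohex-3-en-1-yl]propanal F1. This is then submitted to a tin hydride radical chain (Bu3SnH, AIBN, slow addition, benzene, 80 °C). The radical is now formed stoichiometrically from the C–Br bond, and the cyclised alkoxyl radical is trapped by fast hydrogen transfer from Sn–H, a known mode of radical cyclisation onto aldehydes, to give 9.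

Step 8. Transmetalation of the hindered, β-branched alkylborane to nickel may be too slow, so that the bromide is consumed by reduction or elimination before C–C coupling. The fallback sets out from 10 and comes back at 15. Hydroboration with 9-BBN followed by NaOH/H2O2 should give drim-7-ene-3β,11-diol F2. Selective iodination of the primary hydroxyl (I2, PPh3, imidazole, CH2Cl2, 0 °C) gives 11-iododrim-7-en-3β-ol F3. Bromide 13 is converted with magnesium in THF into the Grignard reagent [(R)-4-[(tert-butyldiphenylsilyl)oxy]-2-methylbutyl]magnesium bromide F4. This is coupled with F3 under copper catalysis (Li2CuCl4 cat., THF, −20 → 0 °C, one extra equivalent of F4 for the free 3-OH) to give 15.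

Step 3. The oxygen nucleophile may attack the internal carbon (methyl ketone formation), or a palladium hydride may isomerise the allyl group, instead of giving the terminal aldehyde. The fallback sets out from 3 and comes back at 6, bypassing 5. The lithium enolate of 3 (LDA, THF, −78 °C) is alkylated in the presence of DMPU with 2-(2-iodoethyl)-1,3-dioxolane, again anti to the isopropenyl group, to give (5S,6S)-6-[2-(1,3-dioxolan-2-yl)ethyl]-2,6-dimethyl-5-(prop-1-en-2-yl)cyclohex-2-en-1-one F5. Mild acetal hydrolysis (PPTS, acetone/H2O, 50 °C) then releases aldehyde 6.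

**Further compounds**
F1 | step 4 | 3-[(1S,6R)-6-(2-bromopropan-2-yl)-1,3-dimethyl-2-oxocyclohex-3-en-1-yl]propanal | CC1=CC[C@@H](C(C)(C)Br)[C@](C)(CCC=O)C1=O
F2 | step 8 | drim-7-ene-3β,11-diol | CC1=CC[C@H]2C(C)(C)[C@@H](O)CC[C@]2(C)[C@H]1CO
F3 | step 8 | 11-iododrim-7-en-3β-ol | CC1=CC[C@H]2C(C)(C)[C@@H](O)CC[C@]2(C)[C@H]1CI
F4 | step 8 | [(R)-4-[(tert-butyldiphenylsilyl)oxy]-2-methylbutyl]magnesium bromide | Br[Mg]C[C@H](C)CCO[Si](c1ccccc1)(c1ccccc1)C(C)(C)C
F5 | step 3 | (5S,6S)-6-[2-(1,3-dioxolan-2-yl)ethyl]-2,6-dimethyl-5-(prop-1-en-2-yl)cyclohex-2-en-1-one | CC1=CC[C@@H](C(C)=C)[C@](C)(CCC2OCCO2)C1=O
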